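**Retrosynthetic overview**
- Last operation: hydrogenolysis of a 5,7-di-O-benzyl lactone. The benzyl groups decide which phenol closes the lactone (acyl ends at C8) and block lactone migration to O5.
- Key disconnection C4–phenyl: the lactone C4 is used as a nucleophile (an enantioenriched β-boryl lactone, a boron homoenolate) and joined to iodobenzene with retention. Both carbons are natively electrophilic.
- The boron homoenolate comes from enantioselective conjugate borylation of the 8-acyl-5,7-bis(benzyloxy)coumarin; the C4 stereocentre is set there.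
- The coumarin comes from hydroarylation/lactonisation of the dibenzylated acylphloroglucinol with ethyl propiolate; the ketone comes from Friedel–Crafts acylation of phloroglucinol.
- Ring order: aromatic ring A and both phenyl rings are bought; the pyranone ring is closed in step 3.

Assumption: the (R)-ligand in step 4 is taken to give the 4R boronate (the sense of induction is not known for this coumarin; if it gives 4S, the (S)-ligand is used), and step 5 is taken to run with retention as for other secondary benzylic pinacol boronates.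

**Step 1**
Reactants: 1 benzene-1,3,5-triol (phloroglucinol); 2 3-phenylpropanoyl chloride
Product: 3 3-phenyl-1-(2,4,6-trihydroxyphenyl)propan-1-one
Conditions: AlCl3 (4 equiv), PhNO2, 60 °C; then ice/aq. HCl
Reagents that add atoms: none
Why: Friedel–Crafts C-acylation of the threefold-symmetric, highly nucleophilic phloroglucinol gives a single mono-ketone, which is deactivated against a second acylation.

**Step 2**
Reactants: 3 3-phenyl-1-(2,4,6-trihydroxyphenyl)propan-1-one
Product: 4 1-[2,4-bis(benzyloxy)-6-hydroxyphenyl]-3-phenylpropan-1-one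
Conditions: BnBr (2.1 equiv), K2CO3 (2.2 equiv), acetone, reflux
Reagents that add atoms: benzyl bromide, BrCc1ccccc1
Why: Williamson etherification alkylates the two most acidic phenols (para and one ortho) while the remaining ortho OH, hydrogen-bonded to the ketone, stays free, so only the OH next to the acyl group can later close the lactone and O5 is blocked against lactone migration.

**Step 3**
Reactants: 4 1-[2,4-bis(benzyloxy)-6-hydroxyphenyl]-3-phenylpropan-1-one; 5 ethyl propiolate
Product: 7 5,7-bis(benzyloxy)-8-(3-phenylpropanoyl)-2H-chromen-2-one, via Z-acrylate ester 6 (not isolated)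
Conditions: Pd(OAc)2 (5 mol %), TFA/CH2Cl2 (1:3), 0 °C to rt
Reagents that add atoms: none
Why: Fujiwara-type Pd-catalysed hydroarylation of the propiolate (a Pechmann-type coumarin annulation) takes place at the ring carbon ortho to the free OH with anti addition, so the Z-acrylate lactonises at once onto that OH and the acyl group is fixed at C8.

**Step 4**
Reactants: 7 5,7-bis(benzyloxy)-8-(3-phenylpropanoyl)-2H-chromen-2-one
Product: 8 (4R)-5,7-bis(benzyloxy)-8-(3-phenylpropanoyl)-4-(4,4,5,5-tetramethyl-1,3,2-dioxaborolan-2-yl)-3,4-dihydro-2H-chromen-2-one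
Conditions: CuCl (5 mol %), (R)-DTBM-SEGPHOS (6 mol %), NaOtBu (10 mol %), B2pin2 (1.2 equiv), t-BuOH (2 equiv), THF, 0 °C to rt
Reagents that add atoms: bis(pinacolato)diboron, CC1(C)OB(OC1(C)C)B1OC(C)(C)C(C)(C)O1
Why: Copper-catalysed enantioselective conjugate borylation (β-boration of an enoate by a chiral bisphosphine–Cu–Bpin species) adds boron to one face of the flat coumarin at C4 and the copper enolate is protonated by t-BuOH, which sets C4 as 4R and turns the electrophilic coumarin C4 into a nucleophilic boron homoenolate.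

**Step 5**
Reactants: 8 (4R)-5,7-bis(benzyloxy)-8-(3-phenylpropanoyl)-4-(4,4,5,5-tetramethyl-1,3,2-dioxaborolan-2-yl)-3,4-dihydro-2H-chromen-2-one; 9 iodobenzene
Product: 10 (4S)-5,7-bis(benzyloxy)-4-phenyl-8-(3-phenylpropanoyl)-3,4-dihydro-2H-chromen-2-one
Conditions: Pd2(dba)3 (5 mol %), PPh3 (80 mol %), Ag2O (1.5 equiv), DME, 85 °C; then recrystallisation
Reagents that add atoms: none
Why: Stereoretentive Suzuki–Miyaura coupling of a secondary benzylic pinacol boronate: Ag2O-promoted transmetalation of the C4–B bond to Ph–Pd–I proceeds with retention and the excess PPh3 suppresses β-hydride elimination back to 7, so the homoenolate carbon is joined to the iodoarene carbon and 4R (C–B) becomes 4S (C–Ph) only through the change in CIP priorities.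

**Step 6**
Reactants: 10 (4S)-5,7-bis(benzyloxy)-4-phenyl-8-(3-phenylpropanoyl)-3,4-dihydro-2H-chromen-2-one
Product: 11 (4S)-5,7-dihydroxy-4-phenyl-8-(3-phenylpropanoyl)-3,4-dihydro-2H-chromen-2-one
Conditions: H2 (1 atm), 10% Pd/C, EtOAc, rt
Reagents that add atoms: none
Why: Hydrogenolysis of the two benzyl ethers under neutral conditions leaves the chelated aryl ketone, the lactone and the non-epimerisable C4 centre untouched and avoids base, which would let the lactone migrate to the freed O5.

**Compound list**
1 | benzene-1,3,5-triol (phloroglucinol) | Oc1cc(O)cc(O)c1 | starting material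
2 | 3-phenylpropanoyl chloride | O=C(Cl)CCc1ccccc1 | starting material
3 | 3-phenyl-1-(2,4,6-trihydroxyphenyl)propan-1-one | O=C(CCc1ccccc1)c1c(O)cc(O)cc1O | intermediate
4 | 1-[2,4-bis(benzyloxy)-6-hydroxyphenyl]-3-phenylpropan-1-one | O=C(CCc1ccccc1)c1c(O)cc(OCc2ccccc2)cc1OCc1ccccc1 | intermediate
5 | ethyl propiolate | C#CC(=O)OCC | starting material
6 | ethyl (2Z)-3-[4,6-bis(benzyloxy)-2-hydroxy-3-(3-phenylpropanoyl)phenyl]prop-2-enoate | CCOC(=O)/C=C\c1c(O)c(C(=O)CCc2ccccc2)c(OCc2ccccc2)cc1OCc1ccccc1 | intermediate
7 | 5,7-bis(benzyloxy)-8-(3-phenylpropanoyl)-2H-chromen-2-one | O=C1C=Cc2c(OCc3ccccc3)cc(OCc3ccccc3)c(C(=O)CCc3ccccc3)c2O1 | intermediate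
8 | (4R)-5,7-bis(benzyloxy)-8-(3-phenylpropanoyl)-4-(4,4,5,5-tetramethyl-1,3,2-dioxaborolan-2-yl)-3,4-dihydro-2H-chromen-2-one | O=C1C[C@@H](B2OC(C)(C)C(C)(C)O2)c2c(OCc3ccccc3)cc(OCc3ccccc3)c(C(=O)CCc3ccccc3)c2O1 | intermediate
9 | iodobenzene | Ic1ccccc1 | starting material
10 | (4S)-5,7-bis(benzyloxy)-4-phenyl-8-(3-phenylpropanoyl)-3,4-dihydro-2H-chromen-2-one | O=C1C[C@@H](c2ccccc2)c2c(OCc3ccccc3)cc(OCc3ccccc3)c(C(=O)CCc3ccccc3)c2O1 | intermediate
11 | (4S)-5,7-dihydroxy-4-phenyl-8-(3-phenylpropanoyl)-3,4-dihydro-2H-chromen-2-one | O=C1C[C@@H](c2ccccc2)c2c(O)cc(O)c(C(=O)CCc3ccccc3)c2O1 | target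

**Total step count:** 6. **Longest linear sequence:** 6.

**Steps most likely to fail, with fallbacks**

Step 5 is the most exposed. The boronate 8 is a hindered secondary benzylic nucleophile flanked by two ortho oxygens, so transmetalation may be slow. Protodeboronation, β-hydride elimination back to 7, or partial loss of enantiopurity are the likely failure modes. The fallback sets out from coumarin 7 and comes back at 10. It is a Hayashi–Miyaura asymmetric 1,4-addition of phenylboronic acid with Rh(acac)(C2H4)2 and (S)-SEGPHOS in dioxane/H2O at 60 °C, which puts the phenyl group on C4 directly in the normal polarity sense. For coumarin itself the R ligand gives the 4R lactone, so the S ligand is chosen for 4S. Compound 8 is bypassed and no new compound arises (F0).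

Step 4 is next. The coumarin is electron-rich and hindered at C4 by the peri benzyloxy group, so conversion or enantioselectivity of the borylation may be poor. The fallback sets out from 7 and comes back at 10 by way of a palladium homoenolate made by C–H activation. Conjugate reduction of 7 (Cu(OAc)2, 1,2-bis(diphenylphosphino)benzene, polymethylhydrosiloxane, t-BuOH, toluene) gives the saturated lactone 5,7-bis(benzyloxy)-8-(3-phenylpropanoyl)-3,4-dihydro-2H-chromen-2-one F3. Ring opening with quinolin-8-amine and AlMe3 in toluene gives the amide 3-[4,6-bis(benzyloxy)-2-hydroxy-3-(3-phenylpropanoyl)phenyl]-N-(quinolin-8-yl)propanamide F4. Aminoquinoline-directed, Pd-catalysed enantioselective benzylic C–H arylation with iodobenzene (Pd2(dba)3, BINOL-derived phosphoramidite, Cs2CO3, xylene, 120 °C) arylates the five-membered palladacycle and gives (3S)-3-[4,6-bis(benzyloxy)-2-hydroxy-3-(3-phenylpropanoyl)phenyl]-3-phenyl-N-(quinolin-8-yl)propanamide F5. TsOH in toluene at reflux then recloses the lactone to 10 with loss of quinolin-8-amine.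

Step 3 is the third risk. TFA may cleave or shift the benzyl ethers, and the acyl-deactivated ring may react slowly or at the other free ring carbon, which cannot lactonise. The fallback sets out from 4 and comes back at 7. Vilsmeier–Haack formylation (POCl3, DMF, 0 °C to rt; aq. NaOAc) ortho to the free OH gives the salicylaldehyde 4,6-bis(benzyloxy)-2-hydroxy-3-(3-phenylpropanoyl)benzaldehyde F1. Wittig olefination with ethyl (triphenylphosphoranylidene)acetate in N,N-diethylaniline at reflux gives ethyl (2E)-3-[4,6-bis(benzyloxy)-2-hydroxy-3-(3-phenylpropanoyl)phenyl]prop-2-enoate F2, which isomerises and lactonises in the same pot to 7.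

**Further compounds**
F1 | step 3 | 4,6-bis(benzyloxy)-2-hydroxy-3-(3-phenylpropanoyl)benzaldehyde | O=Cc1c(O)c(C(=O)CCc2ccccc2)c(OCc2ccccc2)cc1OCc1ccccc1
F2 | step 3 | ethyl (2E)-3-[4,6-bis(benzyloxy)-2-hydroxy-3-(3-phenylpropanoyl)phenyl]prop-2-enoate | CCOC(=O)/C=C/c1c(O)c(C(=O)CCc2ccccc2)c(OCc2ccccc2)cc1OCc1ccccc1
F3 | step 4 | 5,7-bis(benzyloxy)-8-(3-phenylpropanoyl)-3,4-dihydro-2H-chromen-2-one | O=C1CCc2c(OCc3ccccc3)cc(OCc3ccccc3)c(C(=O)CCc3ccccc3)c2O1
F4 | step 4 | 3-[4,6-bis(benzyloxy)-2-hydroxy-3-(3-phenylpropanoyl)phenyl]-N-(quinolin-8-yl)propanamide | O=C(CCc1c(OCc2ccccc2)cc(OCc2ccccc2)c(C(=O)CCc2ccccc2)c1O)Nc1cccc2cccnc12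
F5 | step 4 | (3S)-3-[4,6-bis(benzyloxy)-2-hydroxy-3-(3-phenylpropanoyl)phenyl]-3-phenyl-N-(quinolin-8-yl)propanamide | O=C(C[C@@H](c1ccccc1)c1c(OCc2ccccc2)cc(OCc2ccccc2)c(C(=O)CCc2ccccc2)c1O)Nc1cccc2cccnc12
F0 | step 5 | none | none
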